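**Plan**

- Isochromene numbering is used (C1, O2, C3, C4, C4a, C5–C8, C8a). The pyran ring O2–C1=C8a–C4a–C4=C3 is the formal [4+2] adduct of a 1-oxadiene (O=C3–C4(OMe)=C4a) and an alkyne (C8a≡C1). C8a is the α-carbon of the vinylogous ester O2–C1=C8a–C8=O, C4a is β to the C3 carbonyl, and the C4a–H of the adduct enolizes toward the C5 ketone.
- Retrosynthesis: cut C4a–C8a and O2–C1 together to reach an acyclic ynone/ene-trione. Its cis 2-methoxy-ene-1,4-dione (C3, C4, C4a, C5) is masked as a 3-methoxyfuran. Further cuts: furan–C6 (acyl substitution), C7–C8 (aldol), furan–side chain (alkylation).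
- Forward: the chain is assembled first (lactate acetal aldol, furyl ketone, butanoate, ynone) and the furan is opened. Both rings then arise in one operation, the carbocycle first through C4a–C8a and the pyran second through O2–C1. Desilylation ends the route.
- Stereochemistry: the only stereocentre, C7, comes from (S)-lactic acid by self-regeneration of stereocentres through its pivalaldehyde acetal. It is quaternary and non-enolizable from step 2 onward.

Key step: step 11

Remark: 3-methoxyfuran and the silyl-protected bromopropanol 9 are taken as purchasable. The carbinol carbon made in step 2 (later the C8 ketone) is carried as a mixture of epimers until it is oxidized in step 8.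

**Route**

Step 1
Reactants: 1 (S)-lactic acid; 2 pivalaldehyde
Product: 3 (2S,5S)-2-tert-butyl-5-methyl-1,3-dioxolan-4-one (cis)
Conditions: p-TsOH·H2O (cat.), H2SO4 (cat.), pentane, reflux, Dean–Stark; crystallization from Et2O/pentane, −78 °C
Reagents that add atoms: none
Why: Acid-catalysed acetalization of an α-hydroxy acid under thermodynamic control should place tert-butyl cis to methyl at the new acetal carbon, and crystallization should deliver the pure cis isomer.

Step 2
Reactants: 3 (2S,5S)-2-tert-butyl-5-methyl-1,3-dioxolan-4-one; 4 3-(trimethylsilyl)prop-2-ynal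
Product: 6 (2S,5R)-2-tert-butyl-5-[1-hydroxy-3-(trimethylsilyl)prop-2-yn-1-yl]-5-methyl-1,3-dioxolan-4-one (both carbinol epimers), via lithium enolate 5 (not isolated)
Conditions: LiN(iPr)2 (LDA), THF, −78 °C; then 4, −78 °C; AcOH, −78 °C
Reagents that add atoms: none
Why: Aldol addition with self-regeneration of stereocentres: the aldehyde should add to the planar enolate on the face trans to the tert-butyl group, so the new C–C bond takes the place of the lactate hydrogen and sets the quaternary carbon (later C7) as 5R, while the carbinol carbon forms unselectively and is removed in step 8.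

Step 3
Reactants: 6 (2S,5R)-2-tert-butyl-5-[1-hydroxy-3-(trimethylsilyl)prop-2-yn-1-yl]-5-methyl-1,3-dioxolan-4-one
Product: 7 (2S,5R)-2-tert-butyl-5-methyl-5-[1-(triethylsilyloxy)-3-(trimethylsilyl)prop-2-yn-1-yl]-1,3-dioxolan-4-one (both epimers at the silyloxy carbon)
Conditions: Et3SiOTf, 2,6-lutidine, CH2Cl2, −78 → 0 °C
Reagents that add atoms: triethylsilyl trifluoromethanesulfonate, CC[Si](CC)(CC)OS(=O)(=O)C(F)(F)F
Why: Silylation of a hindered secondary alcohol with a silyl triflate should protect the carbinol against the organolithium of step 5 without touching the acetal or the quaternary centre.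

Step 4
Reactants: 8 3-methoxyfuran; 9 (3-bromopropoxy)(tert-butyl)diphenylsilane
Product: 11 tert-butyl[3-(3-methoxyfuran-2-yl)propoxy]diphenylsilane, via 2-lithio-3-methoxyfuran 10 (not isolated)
Conditions: n-BuLi, THF, −78 → 0 °C; then 9, DMPU, −78 °C → rt
Reagents that add atoms: none
Why: Directed metalation should occur at C2 of the furan (α to the ring oxygen and ortho to methoxy), and the furyllithium should be alkylated by the primary bromide in an SN2 reaction.

Step 5
Reactants: 11 tert-butyl[3-(3-methoxyfuran-2-yl)propoxy]diphenylsilane; 7 (2S,5R)-2-tert-butyl-5-methyl-5-[1-(triethylsilyloxy)-3-(trimethylsilyl)prop-2-yn-1-yl]-1,3-dioxolan-4-one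
Product: 14 (2R)-1-{5-[3-(tert-butyldiphenylsilyloxy)propyl]-4-methoxyfuran-2-yl}-2-hydroxy-2-methyl-3-(triethylsilyloxy)-5-(trimethylsilyl)pent-4-yn-1-one (both C3 epimers), via 5-lithiofuran 12 (not isolated), via lithium hemiketal alkoxide 13 (not isolated)
Conditions: 11, n-BuLi, THF, −78 → 0 °C; then 7, −78 → −40 °C; AcOH, then aqueous work-up
Reagents that add atoms: none
Why: α-Lithiation at the free C5 of the furan followed by nucleophilic acyl substitution at the activated acetal-lactone carbonyl (organolithium addition to a 1,3-dioxolan-4-one) should stop at the tetrahedral adduct 13 at low temperature, which on work-up collapses to the ketone and releases pivalaldehyde and the free tertiary alcohol, the quaternary centre staying untouched.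

Step 6
Reactants: 14 (2R)-1-{5-[3-(tert-butyldiphenylsilyloxy)propyl]-4-methoxyfuran-2-yl}-2-hydroxy-2-methyl-3-(triethylsilyloxy)-5-(trimethylsilyl)pent-4-yn-1-one
Product: 15 (2R)-1-{5-[3-(tert-butyldiphenylsilyloxy)propyl]-4-methoxyfuran-2-yl}-2-methyl-1-oxo-3-(triethylsilyloxy)-5-(trimethylsilyl)pent-4-yn-2-yl butanoate (both C3 epimers)
Conditions: (PrCO)2O, DMAP, Et3N, CH2Cl2, rt → 40 °C
Reagents that add atoms: butanoic anhydride, CCCC(=O)OC(=O)CCC
Why: DMAP-catalysed acylation of a tertiary α-ketol, as used on the C7 hydroxyl of azaphilones, should work here because the ketone has no enolizable position and the centre cannot epimerize.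

Step 7
Reactants: 15 (2R)-1-{5-[3-(tert-butyldiphenylsilyloxy)propyl]-4-methoxyfuran-2-yl}-2-methyl-1-oxo-3-(triethylsilyloxy)-5-(trimethylsilyl)pent-4-yn-2-yl butanoate
Product: 16 (2R)-1-{5-[3-(tert-butyldiphenylsilyloxy)propyl]-4-methoxyfuran-2-yl}-3-hydroxy-2-methyl-1-oxo-5-(trimethylsilyl)pent-4-yn-2-yl butanoate (both C3 epimers)
Conditions: HF·pyridine, pyridine, THF, 0 °C
Reagents that add atoms: none
Why: Buffered fluoride desilylation should cleave the triethylsilyl ether selectively over the primary tert-butyldiphenylsilyl ether and the alkynyl silane, and the weakly acidic medium should suppress acyl migration.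

Step 8
Reactants: 16 (2R)-1-{5-[3-(tert-butyldiphenylsilyloxy)propyl]-4-methoxyfuran-2-yl}-3-hydroxy-2-methyl-1-oxo-5-(trimethylsilyl)pent-4-yn-2-yl butanoate
Product: 17 (2R)-1-{5-[3-(tert-butyldiphenylsilyloxy)propyl]-4-methoxyfuran-2-yl}-2-methyl-1,3-dioxo-5-(trimethylsilyl)pent-4-yn-2-yl butanoate
Conditions: Dess–Martin periodinane, CH2Cl2, 0 °C → rt
Reagents that add atoms: none
Why: Dess–Martin oxidation of a propargylic alcohol should give the ynone under near-neutral conditions and removes the undefined carbinol centre, leaving C7 as the only stereocentre.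

Step 9
Reactants: 17 (2R)-1-{5-[3-(tert-butyldiphenylsilyloxy)propyl]-4-methoxyfuran-2-yl}-2-methyl-1,3-dioxo-5-(trimethylsilyl)pent-4-yn-2-yl butanoate
Product: 18 (2R)-1-{5-[3-(tert-butyldiphenylsilyloxy)propyl]-4-methoxyfuran-2-yl}-2-methyl-1,3-dioxopent-4-yn-2-yl butanoate
Conditions: Bu4NF, AcOH, THF, −78 °C
Reagents that add atoms: none
Why: Fluoride-induced protodesilylation of a ketone-activated alkynyl silane should be fast at low temperature, and the acetic acid buffer should protect the 2-acyloxy-1,3-diketone and the silyl ether.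

Step 10
Reactants: 18 (2R)-1-{5-[3-(tert-butyldiphenylsilyloxy)propyl]-4-methoxyfuran-2-yl}-2-methyl-1,3-dioxopent-4-yn-2-yl butanoate
Product: 20 (4R,7E)-12-(tert-butyldiphenylsilyloxy)-8-methoxy-4-methyl-3,5,6,9-tetraoxododec-7-en-1-yn-4-yl butanoate (the two acyl groups cis on the double bond), via furan epoxide 19 (not isolated)
Conditions: dimethyldioxirane (acetone solution), CH2Cl2, −78 → −20 °C; concentrate cold, use directly
Reagents that add atoms: dimethyldioxirane, CC1(C)OO1
Why: Oxidative furan ring-opening: epoxidation of the most electron-rich, tetrasubstituted enol-ether bond of the furan (the methoxy- and alkyl-bearing carbons) should give 19, which opens to the cis ene-1,4-dione, while the electron-poor ynone is not attacked.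

Step 11
Reactants: 20 (4R,7E)-12-(tert-butyldiphenylsilyloxy)-8-methoxy-4-methyl-3,5,6,9-tetraoxododec-7-en-1-yn-4-yl butanoate
Product: 24 (7R)-3-[3-(tert-butyldiphenylsilyloxy)propyl]-5-hydroxy-4-methoxy-7-methyl-6,8-dioxo-7,8-dihydro-6H-isochromen-7-yl butanoate, via ammonium allenolate 21 (not isolated), via ring-closed zwitterion 22 (not isolated), via keto tautomer 23 (not isolated)
Conditions: DABCO (20 mol %), CH2Cl2 (0.005 M), 0 °C → rt
Reagents that add atoms: none
Why: Proposed new method: DABCO should add to C1 of the terminal ynone of 20 to give the β-ammonium allenolate 21, whose α-carbon C8a adds in Michael fashion to C4a (β to the C3 ketone) to give 22, after which the C3 enolate oxygen attacks C1 and expels DABCO to give the 4H-pyran 23, which enolizes at the doubly allylic C4a–H toward the C5 ketone to give 24. The closest known reactions are the amine-catalysed formal [4+2] annulations of terminal ynones or allenoates with 1-oxadienes to 4H-pyrans and the intramolecular Rauhut–Currier reaction; their combination in one intramolecular event on an ene-trione has, as far as can be judged, not been described. The carbocycle (C4a, C5, C6, C7, C8, C8a) closes 6-exo-trig (enolendo) through the C4a–C8a bond, and the pyran ring (O2, C1, C8a, C4a, C4, C3) closes 6-endo-trig through O2–C1 addition–elimination. No new stereocentre remains, because C4a is sp3 only in 22 and 23 and becomes trigonal on enolization, and C7, quaternary with no enolizable neighbour, is not touched. The step needs C–C bond formation at C4a and not at the methoxy-bearing C4 (seven-membered ring, loss of methoxide) or at the C5 carbonyl (reversible 1,2-addition that cannot release the catalyst); the four-atom tether C5–C8 should make the six-membered closure the fastest, and only this path ends in irreversible expulsion of DABCO. High dilution should suppress intermolecular oligomerization of the ynone.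

Step 12
Reactants: 24 (7R)-3-[3-(tert-butyldiphenylsilyloxy)propyl]-5-hydroxy-4-methoxy-7-methyl-6,8-dioxo-7,8-dihydro-6H-isochromen-7-yl butanoate
Product: 25 (7R)-5-hydroxy-3-(3-hydroxypropyl)-4-methoxy-7-methyl-6,8-dioxo-7,8-dihydro-6H-isochromen-7-yl butanoate (target)
Conditions: HF·pyridine, pyridine, THF, 0 °C → rt
Reagents that add atoms: none
Why: Fluoride cleavage of the primary silyl ether under mildly acidic, non-nucleophilic conditions should leave the butanoate, the enol and the amine-sensitive pyran ring intact.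

**Compound list**

1 | (S)-lactic acid, (2S)-2-hydroxypropanoic acid | C[C@H](O)C(=O)O | starting material
2 | pivalaldehyde (2,2-dimethylpropanal) | CC(C)(C)C=O | starting material
3 | (2S,5S)-2-tert-butyl-5-methyl-1,3-dioxolan-4-one | C[C@@H]1O[C@H](C(C)(C)C)OC1=O | intermediate
4 | 3-(trimethylsilyl)prop-2-ynal | C[Si](C)(C)C#CC=O | starting material
5 | lithium (2S)-2-tert-butyl-5-methyl-1,3-dioxol-4-olate (lithium enolate of 3) | CC1=C(O[Li])O[C@@H](C(C)(C)C)O1 | intermediate (not isolated)
6 | (2S,5R)-2-tert-butyl-5-[1-hydroxy-3-(trimethylsilyl)prop-2-yn-1-yl]-5-methyl-1,3-dioxolan-4-one, both carbinol epimers | C[C@]1(C(O)C#C[Si](C)(C)C)O[C@H](C(C)(C)C)OC1=O | intermediate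
7 | (2S,5R)-2-tert-butyl-5-methyl-5-[1-(triethylsilyloxy)-3-(trimethylsilyl)prop-2-yn-1-yl]-1,3-dioxolan-4-one, both epimers at the silyloxy carbon | C[C@]1(C(O[Si](CC)(CC)CC)C#C[Si](C)(C)C)O[C@H](C(C)(C)C)OC1=O | intermediate
8 | 3-methoxyfuran | COc1ccoc1 | starting material
9 | (3-bromopropoxy)(tert-butyl)diphenylsilane | BrCCCO[Si](c1ccccc1)(c1ccccc1)C(C)(C)C | starting material
10 | 2-lithio-3-methoxyfuran | COc1ccoc1[Li] | intermediate (not isolated)
11 | tert-butyl[3-(3-methoxyfuran-2-yl)propoxy]diphenylsilane | COc1ccoc1CCCO[Si](c1ccccc1)(c1ccccc1)C(C)(C)C | intermediate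
12 | tert-butyl[3-(5-lithio-3-methoxyfuran-2-yl)propoxy]diphenylsilane | COc1cc([Li])oc1CCCO[Si](c1ccccc1)(c1ccccc1)C(C)(C)C | intermediate (not isolated)
13 | lithium hemiketal alkoxide from addition of 12 to the lactone carbonyl of 7 (hemiketal carbon undefined) | C[C@]1(C(O[Si](CC)(CC)CC)C#C[Si](C)(C)C)O[C@H](C(C)(C)C)OC1(O[Li])c1cc(OC)c(CCCO[Si](c2ccccc2)(c2ccccc2)C(C)(C)C)o1 | intermediate (not isolated)
14 | (2R)-1-{5-[3-(tert-butyldiphenylsilyloxy)propyl]-4-methoxyfuran-2-yl}-2-hydroxy-2-methyl-3-(triethylsilyloxy)-5-(trimethylsilyl)pent-4-yn-1-one, both C3 epimers | C[C@@](O)(C(O[Si](CC)(CC)CC)C#C[Si](C)(C)C)C(=O)c1cc(OC)c(CCCO[Si](c2ccccc2)(c2ccccc2)C(C)(C)C)o1 | intermediate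
15 | (2R)-1-{5-[3-(tert-butyldiphenylsilyloxy)propyl]-4-methoxyfuran-2-yl}-2-methyl-1-oxo-3-(triethylsilyloxy)-5-(trimethylsilyl)pent-4-yn-2-yl butanoate, both C3 epimers | CCCC(=O)O[C@](C)(C(O[Si](CC)(CC)CC)C#C[Si](C)(C)C)C(=O)c1cc(OC)c(CCCO[Si](c2ccccc2)(c2ccccc2)C(C)(C)C)o1 | intermediate
16 | (2R)-1-{5-[3-(tert-butyldiphenylsilyloxy)propyl]-4-methoxyfuran-2-yl}-3-hydroxy-2-methyl-1-oxo-5-(trimethylsilyl)pent-4-yn-2-yl butanoate, both C3 epimers | CCCC(=O)O[C@](C)(C(O)C#C[Si](C)(C)C)C(=O)c1cc(OC)c(CCCO[Si](c2ccccc2)(c2ccccc2)C(C)(C)C)o1 | intermediate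
17 | (2R)-1-{5-[3-(tert-butyldiphenylsilyloxy)propyl]-4-methoxyfuran-2-yl}-2-methyl-1,3-dioxo-5-(trimethylsilyl)pent-4-yn-2-yl butanoate | CCCC(=O)O[C@](C)(C(=O)C#C[Si](C)(C)C)C(=O)c1cc(OC)c(CCCO[Si](c2ccccc2)(c2ccccc2)C(C)(C)C)o1 | intermediate
18 | (2R)-1-{5-[3-(tert-butyldiphenylsilyloxy)propyl]-4-methoxyfuran-2-yl}-2-methyl-1,3-dioxopent-4-yn-2-yl butanoate | CCCC(=O)O[C@](C)(C(=O)C#C)C(=O)c1cc(OC)c(CCCO[Si](c2ccccc2)(c2ccccc2)C(C)(C)C)o1 | intermediate
19 | epoxide of 18 across the methoxy- and alkyl-bearing furan carbons (ring carbons undefined) | CCCC(=O)O[C@](C)(C(=O)C#C)C(=O)C1=CC2(OC)OC2(CCCO[Si](c3ccccc3)(c3ccccc3)C(C)(C)C)O1 | intermediate (not isolated)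
20 | (4R,7E)-12-(tert-butyldiphenylsilyloxy)-8-methoxy-4-methyl-3,5,6,9-tetraoxododec-7-en-1-yn-4-yl butanoate | CCCC(=O)O[C@](C)(C(=O)C#C)C(=O)C(=O)/C=C(/OC)C(=O)CCCO[Si](c1ccccc1)(c1ccccc1)C(C)(C)C | intermediate
21 | β-ammonium allenolate zwitterion from addition of DABCO to C1 of 20 | CCCC(=O)O[C@](C)(C([O-])=C=C[N+]12CCN(CC1)CC2)C(=O)C(=O)/C=C(/OC)C(=O)CCCO[Si](c1ccccc1)(c1ccccc1)C(C)(C)C | intermediate (not isolated)
22 | ring-closed zwitterion: cyclohexanetrione with exocyclic vinylammonium at C8a and the C3 enolate on C4a (C4a undefined) | CCCC(=O)O[C@]1(C)C(=O)C(=C[N+]23CCN(CC2)CC3)C(C(OC)=C([O-])CCCO[Si](c2ccccc2)(c2ccccc2)C(C)(C)C)C(=O)C1=O | intermediate (not isolated)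
23 | (7R)-3-[3-(tert-butyldiphenylsilyloxy)propyl]-4-methoxy-7-methyl-5,6,8-trioxo-5,6,7,8-tetrahydro-4aH-isochromen-7-yl butanoate (C4a undefined) | CCCC(=O)O[C@]1(C)C(=O)C2=COC(CCCO[Si](c3ccccc3)(c3ccccc3)C(C)(C)C)=C(OC)C2C(=O)C1=O | intermediate (not isolated)
24 | (7R)-3-[3-(tert-butyldiphenylsilyloxy)propyl]-5-hydroxy-4-methoxy-7-methyl-6,8-dioxo-7,8-dihydro-6H-isochromen-7-yl butanoate | CCCC(=O)O[C@]1(C)C(=O)C2=COC(CCCO[Si](c3ccccc3)(c3ccccc3)C(C)(C)C)=C(OC)C2=C(O)C1=O | intermediate
25 | (7R)-5-hydroxy-3-(3-hydroxypropyl)-4-methoxy-7-methyl-6,8-dioxo-7,8-dihydro-6H-isochromen-7-yl butanoate | CCCC(=O)O[C@]1(C)C(=O)C2=COC(CCCO)=C(OC)C2=C(O)C1=O | target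

**Step count and risks**

Total step count: 12. Longest linear sequence: 11 steps (steps 1–3 and 5–12, from (S)-lactic acid); step 4 is the convergent branch.

Steps most likely to fail:

1. Step 11 (proposed new method). The allenolate may close on the methoxy-bearing C4 with loss of methoxide, or rest as the 1,2-adduct at the C5 ketone. The amine may also degrade the vicinal tricarbonyl unit before ring closure. The fallback uses known chemistry and sets out from 18. Conjugate addition of methanol to the ynone (MeOH, cat. trimethylphosphine, CH2Cl2) should give (2R,4E)-1-{5-[3-(tert-butyldiphenylsilyloxy)propyl]-4-methoxyfuran-2-yl}-5-methoxy-2-methyl-1,3-dioxopent-4-en-2-yl butanoate F1. Furan opening with dimethyldioxirane as in step 10 should give (1E,4R,7E)-12-(tert-butyldiphenylsilyloxy)-1,8-dimethoxy-4-methyl-3,5,6,9-tetraoxododeca-1,7-dien-4-yl butanoate F2. Heating in toluene (80–110 °C) should effect an intramolecular inverse-electron-demand oxa-Diels–Alder reaction of the 1-oxadiene with the enol ether, which forms C4a–C8a and O2–C1 and gives the cyclic acetal (7R)-3-[3-(tert-butyldiphenylsilyloxy)propyl]-1,4-dimethoxy-7-methyl-5,6,8-trioxo-4a,5,6,7,8,8a-hexahydro-1H-isochromen-7-yl butanoate F3. Pyridinium p-toluenesulfonate in toluene should eliminate methanol and, after enolization, return the route at 24.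

2. Step 10. The oxidant may attack the product enol ether or the ynone, or epoxidation of the acyl-deactivated furan may be too slow and let the material decompose. The fallback sets out from 18 and replaces the direct oxidation by a two-stage unmasking. N-Bromosuccinimide in MeOH with NaHCO3 at −30 °C should give the 2,5-dimethoxylated dihydrofuran (2R)-1-{5-[3-(tert-butyldiphenylsilyloxy)propyl]-2,4,5-trimethoxy-2,5-dihydrofuran-2-yl}-2-methyl-1,3-dioxopent-4-yn-2-yl butanoate F4. Mild hydrolysis (pyridinium p-toluenesulfonate, acetone/H2O) should then release the cis ene-dione under non-oxidizing conditions and return the route at 20.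

3. Step 5. Addition to the hindered lactone carbonyl may be incomplete, or premature collapse of the tetrahedral adduct may allow a second addition. The fallback sets out from 7. Opening the dioxolanone with MeNH(OMe)·HCl and i-PrMgCl in THF (−20 → 0 °C) should give the Weinreb amide (2R)-2-hydroxy-N-methoxy-N,2-dimethyl-3-(triethylsilyloxy)-5-(trimethylsilyl)pent-4-ynamide F5. After deprotonation of its tertiary hydroxyl with i-PrMgCl, addition of furyllithium 12 should stop at the stable chelate and return the route at 14.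

**Further compounds**

F1 | step 11 | (2R,4E)-1-{5-[3-(tert-butyldiphenylsilyloxy)propyl]-4-methoxyfuran-2-yl}-5-methoxy-2-methyl-1,3-dioxopent-4-en-2-yl butanoate | CCCC(=O)O[C@](C)(C(=O)/C=C/OC)C(=O)c1cc(OC)c(CCCO[Si](c2ccccc2)(c2ccccc2)C(C)(C)C)o1
F2 | step 11 | (1E,4R,7E)-12-(tert-butyldiphenylsilyloxy)-1,8-dimethoxy-4-methyl-3,5,6,9-tetraoxododeca-1,7-dien-4-yl butanoate | CCCC(=O)O[C@](C)(C(=O)/C=C/OC)C(=O)C(=O)/C=C(/OC)C(=O)CCCO[Si](c1ccccc1)(c1ccccc1)C(C)(C)C
F3 | step 11 | (7R)-3-[3-(tert-butyldiphenylsilyloxy)propyl]-1,4-dimethoxy-7-methyl-5,6,8-trioxo-4a,5,6,7,8,8a-hexahydro-1H-isochromen-7-yl butanoate (isomers at C1, C4a, C8a) | CCCC(=O)O[C@]1(C)C(=O)C2C(OC)OC(CCCO[Si](c3ccccc3)(c3ccccc3)C(C)(C)C)=C(OC)C2C(=O)C1=O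
F4 | step 10 | (2R)-1-{5-[3-(tert-butyldiphenylsilyloxy)propyl]-2,4,5-trimethoxy-2,5-dihydrofuran-2-yl}-2-methyl-1,3-dioxopent-4-yn-2-yl butanoate (ring diastereomers) | CCCC(=O)O[C@](C)(C(=O)C#C)C(=O)C1(OC)C=C(OC)C(OC)(CCCO[Si](c2ccccc2)(c2ccccc2)C(C)(C)C)O1
F5 | step 5 | (2R)-2-hydroxy-N-methoxy-N,2-dimethyl-3-(triethylsilyloxy)-5-(trimethylsilyl)pent-4-ynamide (both C3 epimers) | CON(C)C(=O)[C@](C)(O)C(O[Si](CC)(CC)CC)C#C[Si](C)(C)C
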